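Numbering used throughout: C1 ketone, C2=C3 furanone alkene, ring oxygen between C3 and C10, C4=C5 with C15 on C4, C6 lactone carbinol, C7, C8 (tiglate), C9H2, C10 with methyl C14, lactone carbons C11 (=C13H2) and C12.

## Analysis of the target

Lychnophorolide B (30) is a furanoheliangolide: a ten-membered carbocycle C1–C10 bridged by an oxygen between C3 and C10, so that C10, C1, C2, C3 and that oxygen form a 3(2H)-furanone. An α-methylene-γ-butyrolactone (O–C6, C7–C11, C11=C13, C12=O) is trans-fused at C6/C7. The C4=C5 alkene is (Z), conjugated to the furanone and carries the hydroxymethyl C15; C8 carries the tiglate. There are four stereocentres: the contiguous triad C6 (R), C7 (R), C8 (S) and the quaternary C10 (R), which is insulated from the triad by C9H2 and must be set independently. The sensitive groups are the methylene lactone (Michael acceptor), the electrophilic furanone, the allylic C6–O bond and the tiglate. The difficulty lies in closing a strained, bridged medium ring with a (Z)-trisubstituted alkene while building the lactone, its methylene and the C6–C7–C8 triad with few oxidation-state changes. The strategy rests on one feature: a trans lactone with C11=C13 and an oxygen on C8, the carbon next to C7. That array is what remains when a propiolate on O6 cyclises onto a C7=C8 alkene and the metal left on C8 is replaced by a heteroatom.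

## Retrosynthetic reasoning

The C15 hydroxyl of 30 is released last from silyl ether 29, because a free primary allylic alcohol would interfere with esterification, iodination and palladium chemistry.

The C11=C13 methylene of 29 is traced to the amine adduct 26 through the quaternary salt 28 (methyl from 27). Masking is needed because the methylene would otherwise capture an alkenylpalladium at C4 in a fast five-membered closure.

The macrocycle 26 is cut at C3–C4, giving the (Z)-alkenyl iodide 25. This bond joins two sp2 carbons, the furanone has only one C–H next to oxygen, and cutting here leaves a fully linear chain. The forward Heck reaction must close a ten-membered ring, bond at C3 and not C2, and keep the alkene geometry.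

Iodide 25 goes back through the methylene lactone 24 to the alkenylsilane 23. Silicon is the placeholder for iodine because it survives the palladium step that builds the lactone, and ipso-substitution keeps the geometry. Tiglate 23 comes from alcohol 21 and acid 22, and 21 from boronate 20 by oxidation with retention.

Boronate 20 is cut at C7–C11 and C8–B, giving propiolate 18 and diboron 19. One event then delivers the lactone ring, the methylene and both C7 and C8 from the single stereocentre C6. Cutting C6–C7 or C7–C8 instead would require a separately prepared chiral partner for each centre.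

Propiolate 18 comes from alcohol 16 and acid 17 without touching C6. Alkenylsilane 16 comes from alkynol 15 by trans-hydrosilylation, which fixes both the position of silicon (C4) and the (Z) geometry.

Alkynol 15 is cut at C5–C6 into enal 13 and alkyne 14. A catalytic asymmetric alkynylation sets C6 under catalyst control, which is required because C10 is too remote to direct it.

Enal 13 is cut at C7=C8 into allyl furanone 11 and 12 (cross-metathesis, (E)-selective).

Furanone 11 is cut at C2–C3 and O–C3, giving hydroxy ketone 8 and formate 9 by way of enolate 10. Ketone 8 comes from amide 7, and 7 from dioxolanone 6.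

Dioxolanone 6 is cut at C9–C10, giving lactate acetal 3 and 4 through enolate 5. The acetal carbon of 3, made from 1 and 2, stores the chirality of lactic acid while C10 is planar and returns it on alkylation.

## Alternatives that were turned down

Alternative 1: The ten-membered ring is not closed but uncovered. A 5–7 fused bicycle with a tertiary alkoxide on C1 and a spiro-epoxide on C4 fragments (Grob type): C1–C5 breaks, C1 becomes the ketone, C4=C5 forms and the epoxide opens to the C15 alkoxide, giving A1.
- For: the reaction class is well understood, there is no entropic penalty, the alkene geometry follows from the antiperiplanar alignment, and C15 emerges as a free hydroxyl. On certainty of forming the ring it is stronger than the chosen plan.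
- Against: A1 still lacks the furanone (C3 must be oxidised, the O–C3 bridge closed, C2=C3 introduced), the lactone (oxidation of the isopropenyl group, ether removal at O6, lactonisation) and the tiglate. The bicyclic substrate also needs three stereocentres (C1, C4, C5) that are set only to be destroyed.
- Comparison: the chosen route is much shorter after the ring-forming step and makes the lactone, C7 and C8 in one operation.

Alternative 2: C3–C4 is the key disconnection. Zerovalent palladium inserts into a (Z)-C4 iodide, the alkenylpalladium adds across C2=C3 of the furanone with bonding at C3, and elimination closes the ring to A2, which lacks C13 and carries silyl ethers at C8 and C15.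
- For: no methylene lactone is present during the palladium step, so no amine mask is needed. On that point it is stronger.
- Against: the C6/C7/C8 array must be assembled by a separate multistep sequence; C13 must be added afterwards by lactone enolate chemistry in a molecule with a base-labile furanone; the C8 silyl ether must be exchanged for the tiglate.
- Comparison: the macrocyclisation risk is the same as in step 15 here. The chosen plan offers the one-step construction of lactone, methylene, C7 and C8 in its place.

Alternative 3: An eight-membered enone (C1 ketone, C2=C5 alkene) whose C10 oxygen bears an alkynyl ether (C3≡C4) undergoes intramolecular [2+2] photocycloaddition forming C2–C3 and C4–C5. Thermal opening of the cyclobutene (C2–C5 breaks) expands eight to ten and creates the furanone, giving A3.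
- For: furanone and medium ring arise together and no macrocyclisation is needed. On entropic grounds it is stronger.
- Against: an alkynyl ether of a hindered tertiary alcohol is hard to make and handle; the regiochemistry of the cycloaddition is uncertain; the C4=C5 geometry depends on the ring fusion of the photoadduct and the conrotatory opening; the product absorbs at the irradiation wavelength; the eight-membered substrate with four stereocentres needs a long synthesis; C13 is still missing.
- Comparison: the chosen route has one unprecedented step in ground-state chemistry, with stereochemistry that follows from the (E)-alkene and syn addition.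

Key step: step 10

Assumption: in step 7 the (R,R)-ProPhenol–zinc catalyst is taken to add the alkynyl group to the enal face that gives the (6S) carbinol, by analogy with its known alkynylations; the (S,S)-ligand would be used if the sense of induction were the reverse.

## Route

Step 1
Reactants: 1 (S)-lactic acid; 2 pivalaldehyde
Product: 3 (2S,5S)-2-tert-butyl-5-methyl-1,3-dioxolan-4-one
Conditions: TsOH·H2O (cat.), H2SO4 (cat.), pentane, reflux, Dean–Stark; recrystallisation, ether/pentane, −78 °C
Reagents that add atoms: none
Why: Acid-catalysed acetalisation under thermodynamic control favours the cis-dioxolanone, which is purified by crystallisation; its acetal carbon stores the chirality of the lactate (self-regeneration of stereocentres).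

Step 2
Reactants: 3 (2S,5S)-2-tert-butyl-5-methyl-1,3-dioxolan-4-one; 4 allyl bromide
Product: 6 (2S,5R)-2-tert-butyl-5-methyl-5-(prop-2-en-1-yl)-1,3-dioxolan-4-one, via lithium enolate 5 (not isolated)
Conditions: LiN(iPr)2, THF, −78 °C; then 4, −78 → −30 °C
Reagents that add atoms: none
Why: Enolate alkylation; the tert-butyl group shields its own face of the planar enolate, so 4 enters anti to it and replaces the former hydrogen with retention, setting the quaternary C10 centre (R).

Step 3
Reactants: 6 (2S,5R)-2-tert-butyl-5-methyl-5-(prop-2-en-1-yl)-1,3-dioxolan-4-one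
Product: 7 (2R)-2-hydroxy-N-methoxy-N,2-dimethylpent-4-enamide
Conditions: MeNH(OMe)·HCl, iPrMgCl, THF, −20 → 0 °C
Reagents that add atoms: N,O-dimethylhydroxylamine hydrochloride, CNOC.Cl
Why: The chloromagnesium amide opens the activated acylal-type lactone and the hemiacetal alkoxide collapses with loss of pivalaldehyde (Weinreb amide formation); the stereocentre is not involved.

Step 4
Reactants: 7 (2R)-2-hydroxy-N-methoxy-N,2-dimethylpent-4-enamide
Product: 8 (3R)-3-hydroxy-3-methylhex-5-en-2-one
Conditions: MeMgBr (3 equiv), THF, 0 °C → rt; aq NH4Cl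
Reagents that add atoms: methylmagnesium bromide, C[Mg]Br
Why: Weinreb ketone synthesis; the first equivalent deprotonates the hydroxyl and the chelated tetrahedral adduct prevents a second addition.

Step 5
Reactants: 8 (3R)-3-hydroxy-3-methylhex-5-en-2-one; 9 ethyl formate
Product: 11 (2R)-2-methyl-2-(prop-2-en-1-yl)furan-3(2H)-one, via formyl ketone sodium enolate 10 (not isolated)
Conditions: NaH (2.5 equiv), 9, THF, 0 °C → rt; then 2 M HCl, rt
Reagents that add atoms: none
Why: Crossed Claisen condensation of the methyl ketone with the non-enolisable formate, then acid-catalysed cyclodehydration of the tertiary hydroxyl onto the formyl carbon, the classical route to 2,2-disubstituted 3(2H)-furanones; C10 is untouched.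

Step 6
Reactants: 11 (2R)-2-methyl-2-(prop-2-en-1-yl)furan-3(2H)-one; 12 (E)-crotonaldehyde
Product: 13 (2E)-4-[(2R)-2-methyl-3-oxo-2,3-dihydrofuran-2-yl]but-2-enal
Conditions: second-generation Hoveyda–Grubbs catalyst RuCl2(H2IMes)(=CH-C6H4-2-OiPr) (5 mol%), 12 (5 equiv), CH2Cl2, 40 °C
Reagents that add atoms: none
Why: Olefin cross-metathesis of a terminal alkene with an enal partner gives the (E)-enal under thermodynamic control; the internal, electron-poor furanone alkene does not take part.

Step 7
Reactants: 13 (2E)-4-[(2R)-2-methyl-3-oxo-2,3-dihydrofuran-2-yl]but-2-enal; 14 tert-butyldimethyl(prop-2-yn-1-yloxy)silane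
Product: 15 (2R)-2-[(2E,4S)-7-[(tert-butyldimethylsilyl)oxy]-4-hydroxyhept-2-en-5-yn-1-yl]-2-methylfuran-3(2H)-one
Conditions: (R,R)-ProPhenol (2,6-bis[[(2R)-2-(hydroxydiphenylmethyl)pyrrolidin-1-yl]methyl]-4-methylphenol, 20 mol%), Me2Zn (3 equiv), Ph3P=O (40 mol%), toluene, 0 → 4 °C; aq NH4Cl
Reagents that add atoms: none
Why: Catalytic asymmetric alkynylation of an aldehyde by a dinuclear zinc alkoxide catalyst, a reaction type that tolerates enals; the catalyst alone sets C6 (S) because C10 is remote, and the weakly basic zinc reagents add 1,2 and spare the furanone.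

Step 8
Reactants: 15 (2R)-2-[(2E,4S)-7-[(tert-butyldimethylsilyl)oxy]-4-hydroxyhept-2-en-5-yn-1-yl]-2-methylfuran-3(2H)-one
Product: 16 (2R)-2-[(2E,4S,5Z)-7-[(tert-butyldimethylsilyl)oxy]-4-hydroxy-6-(triethylsilyl)hepta-2,5-dien-1-yl]-2-methylfuran-3(2H)-one
Conditions: [Cp*Ru(MeCN)3]PF6 (5 mol%), Et3SiH (1.2 equiv), CH2Cl2, 0 °C → rt
Reagents that add atoms: triethylsilane, CC[SiH](CC)CC
Why: Ruthenium-catalysed trans-hydrosilylation of a propargylic alcohol places silicon on the alkyne carbon distal to the free hydroxyl (C4) and adds H and Si anti, which gives the (Z)-alkenylsilane with silicon where C3 will later be attached; alkenes are not hydrosilylated by this catalyst.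

Step 9
Reactants: 16 (2R)-2-[(2E,4S,5Z)-7-[(tert-butyldimethylsilyl)oxy]-4-hydroxy-6-(triethylsilyl)hepta-2,5-dien-1-yl]-2-methylfuran-3(2H)-one; 17 propiolic acid
Product: 18 (2E,4S,5Z)-7-[(tert-butyldimethylsilyl)oxy]-1-[(2R)-2-methyl-3-oxo-2,3-dihydrofuran-2-yl]-6-(triethylsilyl)hepta-2,5-dien-4-yl prop-2-ynoate
Conditions: 17, N,N'-dicyclohexylcarbodiimide, DMAP (5 mol%), CH2Cl2, −20 → 0 °C
Reagents that add atoms: none
Why: Carbodiimide (Steglich) esterification at low temperature, which limits conjugate addition to the ynoate; the C6–O bond is not broken, so the configuration is retained.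

Step 10
Reactants: 18 (2E,4S,5Z)-7-[(tert-butyldimethylsilyl)oxy]-1-[(2R)-2-methyl-3-oxo-2,3-dihydrofuran-2-yl]-6-(triethylsilyl)hepta-2,5-dien-4-yl prop-2-ynoate; 19 bis(pinacolato)diboron
Product: 20 (4S,5S)-5-[(1Z)-3-[(tert-butyldimethylsilyl)oxy]-2-(triethylsilyl)prop-1-en-1-yl]-3-methylidene-4-[(1S)-2-[(2R)-2-methyl-3-oxo-2,3-dihydrofuran-2-yl]-1-(4,4,5,5-tetramethyl-1,3,2-dioxaborolan-2-yl)ethyl]oxolan-2-one (6S,7S,8S,10R)
Conditions: Pd(OAc)2 (10 mol%), 19 (2 equiv), MeOH (2 equiv), toluene, 50 °C
Reagents that add atoms: none
Why: Proposed new method: the closest known reaction type is the Pd(OAc)2-catalysed borylative cyclisation of 1,6-enynes with 19, which is established for carbon- and heteroatom-linked enynes with terminal alkenes but not for a propiolate ester tether or an internal alkene. Methanolysis of the palladium–boron species formed from Pd(OAc)2 and 19 should give a hydridopalladium species that hydropalladates the C11≡C13 triple bond with hydrogen on C13 and the metal on C11, the carbon next to the ester carbonyl, as is usual for alkynoates. The C11 alkenylpalladium then inserts the C7=C8 alkene by 5-exo-trig syn-carbopalladation, which forms C7–C11 and closes the γ-lactone. C7 is controlled by C6: in the cyclisation transition state the bulky silylated alkenyl group on C6 lies pseudo-equatorial and away from the reacting alkene, which leads to the 6,7-trans lactone. C8 is fixed relative to C7 by the (E) geometry of the alkene together with syn addition, and the secondary C8–Pd bond is converted into C8–B with retention by transmetalation with 19 and reductive elimination, which returns zerovalent palladium to the cycle. The step needs boron transfer to be faster than β-hydride loss towards C7 or C9, for which excess 19 and the phosphine-free catalyst are chosen, and it needs the alkenylpalladium to select C7=C8 over C4=C5, which the trisubstitution and the silyl group on C4 should ensure, since insertion there would put palladium on a fully substituted carbon.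

Step 11
Reactants: 20 the C8 pinacol boronate (6S,7S,8S,10R)
Product: 21 (4R,5S)-5-[(1Z)-3-[(tert-butyldimethylsilyl)oxy]-2-(triethylsilyl)prop-1-en-1-yl]-4-[(1S)-1-hydroxy-2-[(2R)-2-methyl-3-oxo-2,3-dihydrofuran-2-yl]ethyl]-3-methylideneoxolan-2-one (6S,7R,8S,10R)
Conditions: NaBO3·4H2O (4 equiv), THF/H2O (1:1), 0 °C → rt
Reagents that add atoms: sodium perborate (NaBO3·4H2O), [Na+].[Na+].O[B-]1(O)OO[B-](O)(O)OO1
Why: Oxidation of a secondary alkylboronate by peroxoborate proceeds by 1,2-migration of carbon from boron to oxygen with retention at C8; perborate is the mildest common reagent for this and is used cold because of the methylene lactone.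

Step 12
Reactants: 21 the C8 alcohol (6S,7R,8S,10R); 22 tiglic acid
Product: 23 the C8 (2E)-2-methylbut-2-enoate of 21 (6S,7R,8S,10R; 4Z alkenylsilane; C15 silyl ether)
Conditions: 22, 2,4,6-trichlorobenzoyl chloride, Et3N, toluene, rt; then 21, DMAP, rt
Reagents that add atoms: none
Why: Yamaguchi esterification through the mixed anhydride acylates hindered secondary alcohols; no bond to C8 is broken and the (E)-acid is the stable isomer.

Step 13
Reactants: 23 the C8 tiglate with the (Z)-alkenylsilane
Product: 24 (1S)-1-[(2S,3R)-2-[(1Z)-3-[(tert-butyldimethylsilyl)oxy]-2-iodoprop-1-en-1-yl]-4-methylidene-5-oxooxolan-3-yl]-2-[(2R)-2-methyl-3-oxo-2,3-dihydrofuran-2-yl]ethyl (2E)-2-methylbut-2-enoate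
Conditions: N-iodosuccinimide (1.2 equiv), 2,6-lutidine (0.5 equiv), (CF3)2CHOH, 0 °C
Reagents that add atoms: N-iodosuccinimide, O=C1CCC(=O)N1I
Why: Ipso-iododesilylation of an alkenylsilane through a β-silyl cation occurs with retention of geometry and is fast in the fluorinated alcohol; the methylene lactone, tiglate and furanone alkenes are electron-poor and should react far more slowly.

Step 14
Reactants: 24 the (Z)-alkenyl iodide with free methylene lactone
Product: 25 the 13-(dimethylamino)-11,13-dihydro derivative of 24 (6S,7R,8S,10R; C11 epimers)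
Conditions: Me2NH (2 M in THF, 2 equiv), THF, 0 °C
Reagents that add atoms: dimethylamine, CNC
Why: Aza-Michael addition to the α-methylene lactone is fast and reversible and removes the alkene that would otherwise intercept the alkenylpalladium in step 15; the new C11 centre is removed again in step 16, so its configuration is irrelevant.

Step 15
Reactants: 25 the amine-masked (Z)-alkenyl iodide
Product: 26 13-(dimethylamino)-11,13-dihydro-15-O-(tert-butyldimethylsilyl)lychnophorolide B (4Z,6R,7R,8S,10R; C11 epimers)
Conditions: Pd(OAc)2 (20 mol%), PPh3 (40 mol%), Ag2CO3 (2 equiv), MeCN (2 mM), 70 °C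
Reagents that add atoms: none
Why: Intramolecular Heck reaction: oxidative addition into the C4–I bond with retention and carbopalladation of C2=C3 with bonding at C3, which is both the β-carbon of the enone and the oxygen-bearing carbon of the enol ether. The α-palladated ketone can reach the C3 hydrogen by equilibration through its oxygen-bound enolate, as in Heck reactions of cyclic enones, and high dilution with a silver base favours ring closure.

Step 16
Reactants: 26 the amine-masked macrocycle; 27 iodomethane
Product: 29 15-O-(tert-butyldimethylsilyl)lychnophorolide B (4Z,6R,7R,8S,10R), via quaternary ammonium iodide 28 (not isolated)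
Conditions: 27 (10 equiv), MeCN, rt; then aq NaHCO3, CH2Cl2, rt
Reagents that add atoms: none
Why: Exhaustive N-methylation then mild base-induced β-elimination of trimethylamine (E1cB through the lactone enolate) restores the C11=C13 methylene without touching the stereocentres.

Step 17
Reactants: 29 15-O-(tert-butyldimethylsilyl)lychnophorolide B
Product: 30 lychnophorolide B (4Z,6R,7R,8S,10R)
Conditions: HF·pyridine, pyridine, THF, 0 °C → rt
Reagents that add atoms: none
Why: Buffered fluoride cleavage of a primary allylic silyl ether; the weakly acidic medium avoids conjugate addition to the methylene lactone and acyl migration of the tiglate.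

## Compound list

1 | (S)-lactic acid | C[C@H](O)C(=O)O | starting material
2 | pivalaldehyde (2,2-dimethylpropanal) | CC(C)(C)C=O | starting material
3 | (2S,5S)-2-tert-butyl-5-methyl-1,3-dioxolan-4-one (cis) | C[C@@H]1O[C@H](C(C)(C)C)OC1=O | intermediate
4 | allyl bromide (3-bromoprop-1-ene) | C=CCBr | starting material
5 | lithium (2S)-2-tert-butyl-5-methyl-1,3-dioxol-4-olate (enolate of 3) | CC1=C([O-])O[C@@H](C(C)(C)C)O1.[Li+] | intermediate
6 | (2S,5R)-2-tert-butyl-5-methyl-5-(prop-2-en-1-yl)-1,3-dioxolan-4-one | C[C@]1(CC=C)O[C@H](C(C)(C)C)OC1=O | intermediate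
7 | (2R)-2-hydroxy-N-methoxy-N,2-dimethylpent-4-enamide | C=CC[C@@](C)(O)C(=O)N(C)OC | intermediate
8 | (3R)-3-hydroxy-3-methylhex-5-en-2-one | C=CC[C@@](C)(O)C(C)=O | intermediate
9 | ethyl formate | CCOC=O | starting material
10 | sodium (1Z,4R)-4-hydroxy-4-methyl-3-oxohepta-1,6-dien-1-olate (enolate of the formyl ketone) | C=CC[C@@](C)(O)C(=O)/C=C\[O-].[Na+] | intermediate
11 | (2R)-2-methyl-2-(prop-2-en-1-yl)furan-3(2H)-one | C=CC[C@@]1(C)OC=CC1=O | intermediate
12 | (E)-crotonaldehyde | C/C=C/C=O | starting material
13 | (2E)-4-[(2R)-2-methyl-3-oxo-2,3-dihydrofuran-2-yl]but-2-enal | O=C/C=C/C[C@@]1(C)OC=CC1=O | intermediate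
14 | tert-butyldimethyl(prop-2-yn-1-yloxy)silane | C#CCO[Si](C)(C)C(C)(C)C | starting material
15 | (2R)-2-[(2E,4S)-7-[(tert-butyldimethylsilyl)oxy]-4-hydroxyhept-2-en-5-yn-1-yl]-2-methylfuran-3(2H)-one | CC(C)(C)[Si](C)(C)OCC#C[C@@H](O)/C=C/C[C@@]1(C)OC=CC1=O | intermediate
16 | (2R)-2-[(2E,4S,5Z)-7-[(tert-butyldimethylsilyl)oxy]-4-hydroxy-6-(triethylsilyl)hepta-2,5-dien-1-yl]-2-methylfuran-3(2H)-one | O[C@H](/C=C(\[Si](CC)(CC)CC)CO[Si](C)(C)C(C)(C)C)/C=C/C[C@@]1(C)OC=CC1=O | intermediate
17 | propiolic acid | C#CC(=O)O | starting material
18 | (2E,4S,5Z)-7-[(tert-butyldimethylsilyl)oxy]-1-[(2R)-2-methyl-3-oxo-2,3-dihydrofuran-2-yl]-6-(triethylsilyl)hepta-2,5-dien-4-yl prop-2-ynoate | C#CC(=O)O[C@H](/C=C(\[Si](CC)(CC)CC)CO[Si](C)(C)C(C)(C)C)/C=C/C[C@@]1(C)OC=CC1=O | intermediate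
19 | bis(pinacolato)diboron | CC1(C)OB(OC1(C)C)B1OC(C)(C)C(C)(C)O1 | starting material
20 | (4S,5S)-5-[(1Z)-3-[(tert-butyldimethylsilyl)oxy]-2-(triethylsilyl)prop-1-en-1-yl]-3-methylidene-4-[(1S)-2-[(2R)-2-methyl-3-oxo-2,3-dihydrofuran-2-yl]-1-(4,4,5,5-tetramethyl-1,3,2-dioxaborolan-2-yl)ethyl]oxolan-2-one (6S,7S,8S,10R) | C=C1C(=O)O[C@H](/C=C(\[Si](CC)(CC)CC)CO[Si](C)(C)C(C)(C)C)[C@H]1[C@@H](B2OC(C)(C)C(C)(C)O2)C[C@@]3(C)OC=CC3=O | intermediate
21 | (4R,5S)-5-[(1Z)-3-[(tert-butyldimethylsilyl)oxy]-2-(triethylsilyl)prop-1-en-1-yl]-4-[(1S)-1-hydroxy-2-[(2R)-2-methyl-3-oxo-2,3-dihydrofuran-2-yl]ethyl]-3-methylideneoxolan-2-one (6S,7R,8S,10R) | C=C1C(=O)O[C@H](/C=C(\[Si](CC)(CC)CC)CO[Si](C)(C)C(C)(C)C)[C@H]1[C@@H](O)C[C@@]3(C)OC=CC3=O | intermediate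
22 | tiglic acid ((2E)-2-methylbut-2-enoic acid) | C/C=C(\C)C(=O)O | starting material
23 | C8 (2E)-2-methylbut-2-enoate of 21: (1S)-1-[(2S,3R)-2-[(1Z)-3-[(tert-butyldimethylsilyl)oxy]-2-(triethylsilyl)prop-1-en-1-yl]-4-methylidene-5-oxooxolan-3-yl]-2-[(2R)-2-methyl-3-oxo-2,3-dihydrofuran-2-yl]ethyl (2E)-2-methylbut-2-enoate | C=C1C(=O)O[C@H](/C=C(\[Si](CC)(CC)CC)CO[Si](C)(C)C(C)(C)C)[C@H]1[C@@H](OC(=O)/C(C)=C/C)C[C@@]3(C)OC=CC3=O | intermediate
24 | (1S)-1-[(2S,3R)-2-[(1Z)-3-[(tert-butyldimethylsilyl)oxy]-2-iodoprop-1-en-1-yl]-4-methylidene-5-oxooxolan-3-yl]-2-[(2R)-2-methyl-3-oxo-2,3-dihydrofuran-2-yl]ethyl (2E)-2-methylbut-2-enoate | C=C1C(=O)O[C@H](/C=C(\I)CO[Si](C)(C)C(C)(C)C)[C@H]1[C@@H](OC(=O)/C(C)=C/C)C[C@@]3(C)OC=CC3=O | intermediate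
25 | 13-(dimethylamino)-11,13-dihydro derivative of 24: the lactone carries CH2NMe2 on C11 instead of the methylidene (6S,7R,8S,10R; C11 epimers) | CN(C)CC1C(=O)O[C@H](/C=C(\I)CO[Si](C)(C)C(C)(C)C)[C@H]1[C@@H](OC(=O)/C(C)=C/C)C[C@@]3(C)OC=CC3=O | intermediate
26 | 13-(dimethylamino)-11,13-dihydro-15-O-(tert-butyldimethylsilyl)lychnophorolide B (4Z,6R,7R,8S,10R; C11 epimers) | CN(C)CC1C(=O)O[C@@H]2/C=C(/CO[Si](C)(C)C(C)(C)C)C3=CC(=O)[C@@](C)(C[C@H](OC(=O)/C(C)=C/C)[C@@H]12)O3 | intermediate
27 | iodomethane | CI | starting material
28 | N-methyl quaternary ammonium iodide of 26 (13-(trimethylammonio) salt) | C[N+](C)(C)CC1C(=O)O[C@@H]2/C=C(/CO[Si](C)(C)C(C)(C)C)C3=CC(=O)[C@@](C)(C[C@H](OC(=O)/C(C)=C/C)[C@@H]12)O3.[I-] | intermediate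
29 | 15-O-(tert-butyldimethylsilyl)lychnophorolide B (4Z,6R,7R,8S,10R) | C=C1C(=O)O[C@@H]2/C=C(/CO[Si](C)(C)C(C)(C)C)C3=CC(=O)[C@@](C)(C[C@H](OC(=O)/C(C)=C/C)[C@@H]12)O3 | intermediate
30 | lychnophorolide B (4Z,6R,7R,8S,10R) | C=C1C(=O)O[C@@H]2/C=C(/CO)C3=CC(=O)[C@@](C)(C[C@H](OC(=O)/C(C)=C/C)[C@@H]12)O3 | target

## Step count and least certain steps

Total: 17 steps. Longest linear sequence: 17 steps from 1; all other partners are commercial and enter directly.

**Step 10 (key step, new method).** Three processes threaten it.
- β-Hydride elimination from the secondary C8 alkylpalladium before boron transfer would lead to diene cycloisomers.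
- The ester prefers the extended conformation, so cyclisation may be slow and the C11 alkenylpalladium may be protonated or borylated without ring closure.
- Zerovalent palladium may ionise the doubly allylic C6–O bond.

Fallback in known chemistry, setting out from 14 and 11 and returning at 21. The lactone and the C7–C8 bond are made by a Barbier allylation.
- Alkynylation of acrolein with 14 under the conditions of step 7 should give (3S)-6-[(tert-butyldimethylsilyl)oxy]hex-1-en-4-yn-3-ol F1.
- Trans-hydrosilylation as in step 8 should give (3S,4Z)-6-[(tert-butyldimethylsilyl)oxy]-5-(triethylsilyl)hexa-1,4-dien-3-ol F2.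
- Esterification with 2-(bromomethyl)acrylic acid (N,N'-diisopropylcarbodiimide, cat. DMAP, 0 °C) gives the 2-(bromomethyl)acrylate F3.
- Ring-closing metathesis with the second-generation Grubbs catalyst RuCl2(PCy3)(H2IMes)(=CHPh) in toluene at 80 °C gives (5S)-3-(bromomethyl)-5-[(1Z)-3-[(tert-butyldimethylsilyl)oxy]-2-(triethylsilyl)prop-1-en-1-yl]furan-2(5H)-one F4.
- In parallel the terminal alkene of 11 is cleaved (OsO4 cat., NaIO4, 2,6-lutidine, dioxane/water) to [(2R)-2-methyl-3-oxo-2,3-dihydrofuran-2-yl]acetaldehyde F5, which is used crude because it can lose the furanone oxygen by β-elimination.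
- Zn dust in THF/aqueous NH4Cl then couples F4 with F5. The allylzinc reacts through C7 on the face opposite the C6 substituent (trans lactone). The ring fixes the allyl unit in the (E)-like geometry, so the chair transition state should give the anti C7/C8 relationship, which is that of 21.

**Step 15.** After carbopalladation at C3 the palladium on C2 has no syn β-hydrogen. The enolate may therefore be protonated instead of eliminating, or the strained ten-membered transition state may lose out to reduction or intermolecular coupling. Loss of dimethylamine at 70 °C would also re-expose the methylene.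

Fallback, from 25, returning at 26: the enolate is accepted as the intended intermediate. A reductive Heck (conjugate addition) closure with Pd(OAc)2, Bu4NCl and HCO2Na in DMF at 60 °C should give the 2,3-dihydro macrocycle F6 (C2H2–C3H, C3 epimers). Soft enolisation (Me3SiOTf, Et3N) gives the C1 trimethylsilyl enol ether F7, in which C2 is the only possible enol carbon. Saegusa–Ito dehydrogenation with Pd(OAc)2 in MeCN restores C2=C3 and gives 26.

**Step 8.** Silicon may be delivered to C5 instead of C4, because the C15 silyloxy group is also propargylic and opposes the directing influence of the free C6 hydroxyl.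

Fallback, from 15, returning at 16: the regiochemistry is controlled from the other side by a hydroxyl-directed, proximal-selective trans-hydrosilylation.
- Chloroacetylation of O6 ((ClCH2CO)2O, pyridine) gives the chloroacetate F8.
- HF·pyridine frees the C15 hydroxyl to give the propargylic alcohol F9.
- [Cp*RuCl]4 with Et3SiH adds silicon to the alkyne carbon next to the free hydroxyl (C4), anti to hydrogen, giving the (Z)-alkenylsilane F10.
- Silylation (tert-butyldimethylsilyl triflate, 2,6-lutidine) gives F11.
- Thiourea with NaHCO3 in ethanol removes the chloroacetate and gives 16.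

**Step 11.** Peroxide may add to the methylene lactone in a conjugate sense, and under the mildly basic conditions the lactone acyl group may migrate from O6 to the new C8 hydroxyl.

Fallback, from 20, returning at 21: the oxidation is carried out on a tetracoordinate boron species with an electrophilic oxidant in weakly acidic medium. KHF2 in aqueous methanol converts 20 into the potassium trifluoroborate F12. Oxone (2KHSO5·KHSO4·K2SO4) in aqueous acetonitrile at 0 °C then oxidises the C–B bond with retention within minutes and gives 21.

## Further compounds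

F1 | step 10 | (3S)-6-[(tert-butyldimethylsilyl)oxy]hex-1-en-4-yn-3-ol | C=C[C@H](O)C#CCO[Si](C)(C)C(C)(C)C
F2 | step 10 | (3S,4Z)-6-[(tert-butyldimethylsilyl)oxy]-5-(triethylsilyl)hexa-1,4-dien-3-ol | C=C[C@H](O)/C=C(\[Si](CC)(CC)CC)CO[Si](C)(C)C(C)(C)C
F3 | step 10 | (3S,4Z)-6-[(tert-butyldimethylsilyl)oxy]-5-(triethylsilyl)hexa-1,4-dien-3-yl 2-(bromomethyl)prop-2-enoate | C=C(CBr)C(=O)O[C@@H](C=C)/C=C(\[Si](CC)(CC)CC)CO[Si](C)(C)C(C)(C)C
F4 | step 10 | (5S)-3-(bromomethyl)-5-[(1Z)-3-[(tert-butyldimethylsilyl)oxy]-2-(triethylsilyl)prop-1-en-1-yl]furan-2(5H)-one | BrCC1=C[C@@H](/C=C(\[Si](CC)(CC)CC)CO[Si](C)(C)C(C)(C)C)OC1=O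
F5 | step 10 | [(2R)-2-methyl-3-oxo-2,3-dihydrofuran-2-yl]acetaldehyde | O=CC[C@@]1(C)OC=CC1=O
F6 | step 15 | 2,3-dihydro derivative of 26 (tetrahydrofuran-3-one; C3 and C11 epimers) | CN(C)CC1C(=O)O[C@@H]2/C=C(/CO[Si](C)(C)C(C)(C)C)C3CC(=O)[C@@](C)(C[C@H](OC(=O)/C(C)=C/C)[C@@H]12)O3
F7 | step 15 | C1 trimethylsilyl enol ether of F6 (C1=C2 enol ether; C3 and C11 epimers) | CN(C)CC1C(=O)O[C@@H]2/C=C(/CO[Si](C)(C)C(C)(C)C)C3C=C(O[Si](C)(C)C)[C@@](C)(C[C@H](OC(=O)/C(C)=C/C)[C@@H]12)O3
F8 | step 8 | O6 chloroacetate of 15 | ClCC(=O)O[C@H](C#CCO[Si](C)(C)C(C)(C)C)/C=C/C[C@@]1(C)OC=CC1=O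
F9 | step 8 | O6 chloroacetate with free C15 hydroxyl | ClCC(=O)O[C@H](C#CCO)/C=C/C[C@@]1(C)OC=CC1=O
F10 | step 8 | O6 chloroacetate of the (Z)-C4 triethylsilyl alkene with free C15 hydroxyl | ClCC(=O)O[C@H](/C=C(\[Si](CC)(CC)CC)CO)/C=C/C[C@@]1(C)OC=CC1=O
F11 | step 8 | O6 chloroacetate of 16 | ClCC(=O)O[C@H](/C=C(\[Si](CC)(CC)CC)CO[Si](C)(C)C(C)(C)C)/C=C/C[C@@]1(C)OC=CC1=O
F12 | step 11 | potassium C8 trifluoroborate corresponding to 20 (6S,7S,8S,10R) | C=C1C(=O)O[C@H](/C=C(\[Si](CC)(CC)CC)CO[Si](C)(C)C(C)(C)C)[C@H]1[C@@H]([B-](F)(F)F)C[C@@]3(C)OC=CC3=O.[K+]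
A1 | alternative 1 | ten-membered 1-ketone with C10 tertiary hydroxyl, (Z)-C4=C5 bearing free C15 hydroxymethyl, C3 triethylsilyl ether, C6 4-methoxybenzyl ether, C7 isopropenyl and C8 tert-butyldimethylsilyl ether | COc1ccc(CO[C@@H]2/C=C(/CO)[C@@H](O[Si](CC)(CC)CC)CC(=O)[C@](C)(O)C[C@H](O[Si](C)(C)C(C)(C)C)[C@H]2C(C)=C)cc1
A2 | alternative 2 | bridged furanone macrocycle lacking C13, with C8 tert-butyldimethylsilyl ether and C15 tert-butyldiphenylsilyl ether | C1C(=O)O[C@@H]2/C=C(/CO[Si](c4ccccc4)(c4ccccc4)C(C)(C)C)C3=CC(=O)[C@@](C)(C[C@H](O[Si](C)(C)C(C)(C)C)[C@@H]12)O3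
A3 | alternative 3 | bridged furanone macrocycle lacking C13, with C8 triethylsilyl ether and C15 tert-butyldimethylsilyl ether | C1C(=O)O[C@@H]2/C=C(/CO[Si](C)(C)C(C)(C)C)C3=CC(=O)[C@@](C)(C[C@H](O[Si](CC)(CC)CC)[C@@H]12)O3
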